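Theta at 118 °C gave D and E in nearly the same proportion as beta at 85 °C.

| setting | alpha | theta | beta | dusk | midnight |
|---|---|---|---|---|---|
| Q | 2 mM | 2 mM | 2 mM | 2.0 mM | 2.0 mM |
| X | 0.12 equiv | 0.28 equiv | 0.43 equiv | 0.500 equiv | 0.170 equiv |
| temperature | 85 °C | 118 °C | 85 °C |  |  |
| remark | run made earlier | run made earlier | run made earlier | at 70 °C until 2.5 min, from then on at 130 °C | at 70 °C throughout |
| time |  |  |  | 8.0 min | 25 min |

| run | time / s | D / % | E / % |
|---|---|---|---|
| alpha | 10.0 | 4.6 | 2.7 |
| alpha | 20.0 | 7.7 | 2.6 |
| alpha | 30.0 | 8.4 | 2.9 |
| alpha | 60.0 | 9.2 | 3.4 |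
| alpha | 120 | 8.8 | 3.9 |
| theta | 10.0 | 10.3 | 2.9 |
| theta | 15.0 | 16.3 | 4.8 |
| theta | 20.0 | 19.3 | 6.3 |
| beta | 10.0 | 5.8 | 1.4 |
| beta | 30.0 | 22.4 | 7.2 |
| beta | 60.0 | 31.1 | 9.5 |
| beta | 80.0 | 32.6 | 9.5 |
| beta | 120 | 33.5 | 10.6 |

(standard deviation of a reading: 0.5 percentage points)

- given per volume of solution although it is solid: X
- the numbers in the tables scatter by 0.5 percentage points (one standard deviation)
- what may be going on: Q + L -> D; X <-> L; Q + L -> E
- at the start none of X is in solution

1. which one finishes higher in share of D in all that became D or E ("neither" within 2 percentage points) (dusk / midnight / neither)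
2. share of D in all that became D or E, dusk
3. share of D in all that became D or E, midnight

I summed the last 3 readings of beta, to thin the scatter, and then those of theta:

beta: sum of D / sum of D + E = 76.7%

theta: sum of D / sum of D + E = 76.6%

I call the beta figure the split: the share of D in D plus E, or the selectivity between the two routes, as read from these runs.

The correction for temperature, beta minus theta, was a reading of 0.028 percentage points, less than the margin of 2 points. Dusk and midnight go outside that range, to 70 °C and 130 °C, but I carried the correction as nil. Both routes are written with one Q and one L, so I took their ratio to hold whatever Q and L stood at. My reckoning therefore put dusk and midnight together at the split, which answers neither.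

The weak link was alpha, which read lower than the split. I reforged it by computing the small product from the large one:

E expected from alpha's mean D = 2.68%; mean E read = 3.40%

That gap of 0.72 points is larger than the scatter of a mean of 3 readings, 0.29 points, so the readings do not clear alpha. Theta at 0.28 equiv and beta at 0.43 equiv do not clear it either: they differ from each other in temperature as well as in X, and both carry more X than midnight at 0.170 equiv. I kept the split for midnight as a judgement resting on the written routes, not on these readings, and left alpha's gap open.

The forecast said 76% for dusk, 74.5% for midnight and neither, on the ground that “the same order in L should leave the share independent of how L is delivered”. Both its numbers lie below my split.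

The flasks gave 76.7% for dusk and 76.7% for midnight, so the answer is neither.

    Q + L → D (k = 20.5 /M/s, Ea = 46.0 kJ/mol)
    X ⇌ L, rate k2*(cs2 - [L]) while solid is left; crystals form when [L] > cs2 (solubility = 0.990 mM, k = 0.0390 /s)
    Q + L → E (k = 6.22 /M/s, Ea = 47.0 kJ/mol)
    (constants at 70 °C)

Dusk ended with more Q converted than midnight, 50.0% against 17.0%. The split turns conversion into D: dusk's 50.0% gives 38.4%, and dusk held 38.4%. In the flask like dusk but with 0.120 equiv of X, Q stood at 88%, so the split gives 9.20% of D, and that flask held 9.21%.

The data are calculated on assumed constants; the scatter is artificial.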